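## Retrosynthetic overview

- **Feature.** In the ten-membered carbocycle, the 1,10-oxirane oxygen bridges the methyl-bearing quaternary C10 and the methine C1. This unit is a C1/C10 vicinal diol minus water, and such a diol is the reductive union of a C10 methyl ketone with a C1 aldehyde.
- **Late stage.** Removing the O6 angelate, the 4,5-oxirane (OH-directed epoxidation of C4=C5) and the C13 methylene leads back to the 1,10-epoxy-6-O-TBS-13-nor-4E-en-12,8-olide. That compound comes from the cis-1,10-diol by C1 mesylation and closure with inversion.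
- **Key disconnection C1–C10.** A SmI2 pinacol coupling of an acyclic keto-aldehyde that already carries the trans γ-lactone (C7, C8), O6 and the 4E-olefin.
- **Keto-aldehyde.** C5–C6 is made by Nozaki–Hiyama–Kishi coupling of a lactone aldehyde with an E-alkenyl iodide from pent-4-yn-1-ol. C7–C8 is made by an Evans succinate syn-aldol with the acetoacetate-ketal aldehyde, followed by lactonisation.
- **Ring order.** γ-Lactone (step 3), ten-membered carbocycle (step 12), 1,10-oxirane (step 14), 4,5-oxirane (step 18).

Key step: step 12

Remark: germacrane numbering (C1–C15, lactone carbonyl C12, exocyclic methylene C13) is used for all intermediates, the acyclic ones included; α and β refer to the usual germacranolide drawing with H7 α.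

## Route

Step 1
Reactants: 1 (R)-4-benzyl-1,3-oxazolidin-2-one; 2 methyl 4-chloro-4-oxobutanoate
Product: 3 methyl 4-[(4R)-4-benzyl-2-oxo-1,3-oxazolidin-3-yl]-4-oxobutanoate
Conditions: Et3N, 4-(dimethylamino)pyridine (cat.), CH2Cl2, 0 °C to rt
Reagents that add atoms: none
Why: N-acylation of the oxazolidinone by the acid chloride under acyl-transfer catalysis is a standard imide formation that leaves the methyl ester and the benzyl-bearing stereocentre untouched.

Step 2
Reactants: 4 ethyl 2-(2-methyl-1,3-dioxolan-2-yl)acetate
Product: 5 2-(2-methyl-1,3-dioxolan-2-yl)acetaldehyde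
Conditions: i-Bu2AlH (1.05 equiv), CH2Cl2, −78 °C; aq. potassium sodium tartrate
Reagents that add atoms: none
Why: Partial ester reduction at −78 °C stops at the aluminium hemiacetal, which releases the aldehyde only on work-up, and the ketal is inert to hydride.

Step 3
Reactants: 3 succinate imide; 5 ketal aldehyde
Product: 8 (7R,8S)-trans-lactone imide, via Z-boron enolate 6 (not isolated), via syn-aldol hydroxy ester 7 (not isolated)
Conditions: 3, Bu2BOTf, i-Pr2NEt, CH2Cl2, −78 to 0 °C; 5, −78 to 0 °C; pH 7 buffer, MeOH, H2O2, 0 °C; crude 7, pyridinium p-toluenesulfonate (cat.), CH2Cl2, rt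
Reagents that add atoms: none
Why: Evans syn-aldol in which soft enolisation takes place only at the imide α-carbon, the chair Zimmerman–Traxler transition state of Z-enolate 6 with one face shielded by the benzyl group sets (7R,8S), and the γ-hydroxy methyl ester 7 lactonises (5-exo-trig acyl substitution) to the trans-lactone because the syn-aldol array places C6 and C9 on opposite faces of the new ring.

Step 4
Reactants: 8 trans-lactone imide
Product: 9 S-ethyl (7R,8S)-lactone thioester
Conditions: EtSH, n-BuLi, THF, 0 °C
Reagents that add atoms: ethanethiol, CCS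
Why: Thiolate transacylation of the exocyclic imide carbonyl removes the auxiliary, since the soft and weakly basic lithium thiolate attacks the most electrophilic carbonyl, attack on the lactone is reversible, and C7 is not enolised at 0 °C.

Step 5
Reactants: 9 lactone thioester
Product: 10 (7R,8S)-lactone aldehyde
Conditions: Et3SiH, Pd/C (10 mol %), acetone, rt
Reagents that add atoms: none
Why: Fukuyama reduction, in which zerovalent palladium inserts into the C–S bond and the silane delivers hydride, gives the aldehyde under neutral conditions, so the epimerisable C7, the β-acyloxy arrangement, the lactone and the ketal survive.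

Step 6
Reactants: 11 pent-4-yn-1-ol
Product: 13 (E)-5-iodo-4-methylpent-4-en-1-ol, via alkenylalane 12 (not isolated)
Conditions: Me3Al (3 equiv), Cp2ZrCl2 (0.25 equiv), CH2Cl2, 0 °C to rt; I2, THF, −30 to 0 °C
Reagents that add atoms: trimethylaluminium, C[Al](C)C; iodine, II
Why: Negishi zirconium-catalysed carboalumination adds methyl and aluminium syn across the terminal alkyne with methyl on the internal carbon, and iodinolysis with retention gives the E-iodide that fixes the C4=C5 geometry.

Step 7
Reactants: 13 iodo alcohol
Product: 14 (E)-5-iodo-4-methylpent-4-enal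
Conditions: Dess–Martin periodinane, CH2Cl2, rt
Reagents that add atoms: none
Why: Dess–Martin oxidation takes the primary alcohol to the aldehyde under neutral conditions that leave the alkenyl iodide untouched.

Step 8
Reactants: 14 iodo aldehyde
Product: 15 (E)-1-iodo-5,5-dimethoxy-2-methylpent-1-ene
Conditions: HC(OMe)3, pyridinium p-toluenesulfonate (cat.), MeOH, rt
Reagents that add atoms: trimethyl orthoformate, COC(OC)OC; methanol, CO
Why: Acid-catalysed acetalisation with orthoformate as water scavenger masks the future C1 aldehyde in a form that falls off later in the same operation as the C10 ketal.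

Step 9
Reactants: 10 lactone aldehyde; 15 alkenyl iodide acetal (1.5 equiv)
Product: 16 (6R,7S,8S)-allylic alcohol
Conditions: CrCl2 (4 equiv), NiCl2 (1 mol %), DMF, rt
Reagents that add atoms: none
Why: Nozaki–Hiyama–Kishi coupling gives, with retention of the E geometry, a non-basic alkenylchromium species that adds only to the aldehyde (lactone, ketal and acetal inert, C7 not enolised), and Felkin–Anh attack anti to the larger C8 branch on the Re face of the aldehyde sets 6R, with O6 syn to C11 in the C5–C8 zigzag as the target requires.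

Step 10
Reactants: 16 allylic alcohol
Product: 17 (6R,7R,8S)-6-O-TBS ether
Conditions: t-BuMe2SiOTf, 2,6-lutidine, CH2Cl2, −78 to −20 °C
Reagents that add atoms: tert-butyldimethylsilyl triflate, CC(C)(C)[Si](C)(C)OS(=O)(=O)C(F)(F)F
Why: Silyl triflate silylation with a hindered pyridine base is fast at low temperature, so O6 is capped before it can attack C12 and move the lactone to O6, and no stereocentre is touched.

Step 11
Reactants: 17 TBS ether
Product: 18 (6R,7R,8S)-keto-aldehyde (C10 methyl ketone and C1 aldehyde on the trans-lactone with 6-O-TBS and 4E-olefin)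
Conditions: pyridinium p-toluenesulfonate (0.2 equiv), acetone–H2O 9:1, 50 °C
Reagents that add atoms: water, O
Why: Mild acid-catalysed hydrolysis frees the dimethyl acetal and the dioxolane ketal in one operation, the secondary TBS ether and the lactone withstand it, and an acidic rather than basic medium avoids E1cB loss of the C8 carboxylate from the β-acyloxy ketone.

Step 12
Reactants: 18 keto-aldehyde
Product: 19 (1S,6R,7R,8S,10R)-1,10-dihydroxy-6-O-TBS-13-nor-germacr-4E-en-12,8-olide (1α,10α-cis-diol)
Conditions: SmI2 (3 equiv), THF, 25 °C, syringe-pump addition of 18 (final 2 mM); aq. potassium sodium tartrate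
Reagents that add atoms: none
Why: SmI2 transfers one electron to the more easily reduced C1 aldehyde, the trivalent-samarium ketyl so formed binds the C10 ketone oxygen, C1 adds to C10, and a second SmI2 completes the samarium diolate that is protonated on work-up. The closest known reaction type is the intramolecular keto-aldehyde pinacol coupling with SmI2 or low-valent titanium (McMurry-type pinacol macrocyclisation), which is established for medium and large carbocycles. The ten-membered carbocycle closes in the 10-exo-trig mode (C1 radical on the carbon of C10=O, oxygen left outside the ring), and slow addition at about 2 mM together with the bend that the trans-lactone and the E-olefin impose on the chain should favour it over dimerisation. C10 should be controlled by C8: with C10 anti to O8 about C8–C9 and the C14 methyl extended away from C8, the C1 arm reaches only the Si face of the ketone without a syn-pentane contact between C7 and C1, which gives 10R. C1 should be controlled by the metal: both oxygens sit on one samarium, the O–C–C–O unit is therefore nearly eclipsed, and the pairing C14/H1 and C9/C2 (cisoid ring torsion as in a cis-cyclodecene) is preferred to the pairing C14/C2, so that the Re face of the aldehyde reacts and the cis-diol (1S,10R) results. The step needs chemoselectivity for the two carbonyls and this one diastereomer: neither carbonyl has an α-leaving group, lactone and allylic silyl ether are inert to SmI2 in the absence of HMPA or water, and without such additives the dialkyl ketone is not reduced on its own, so that a 6-exo ketyl–olefin closure of C10 on C5 cannot start.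

Step 13
Reactants: 19 cis-diol
Product: 20 (1S,6R,7R,8S,10R)-C1 mesylate with free C10 hydroxyl
Conditions: MeSO2Cl (1.2 equiv), Et3N, CH2Cl2, −20 to 0 °C
Reagents that add atoms: methanesulfonyl chloride, CS(=O)(=O)Cl
Why: Chemoselective sulfonylation, in which the secondary C1 hydroxyl is mesylated while the tertiary C10 hydroxyl is too hindered to react at or below 0 °C, and no stereocentre is touched.

Step 14
Reactants: 20 hydroxy mesylate
Product: 21 (1R,6R,7R,8S,10R)-1,10-epoxy-6-O-TBS-13-nor-germacr-4E-en-12,8-olide
Conditions: KN(SiMe3)2 (1.05 equiv), THF, −78 to 0 °C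
Reagents that add atoms: none
Why: Intramolecular Williamson-type 3-exo-tet displacement, in which the C10 alkoxide attacks C1 anti to the mesylate, keeps the C10–O bond and inverts C1 from S to R, which turns the cis-diol into the trans-(1R,10R)-oxirane, O–H deprotonation by one equivalent of base being faster than lactone enolisation.

Step 15
Reactants: 21 epoxy lactone
Product: 23 (11S)-11-(dimethylaminomethyl) lactone, via lithium enolate 22 (not isolated)
Conditions: LiN(i-Pr)2 (1.3 equiv), THF, −78 °C; CH2=NMe2+ I−, −78 °C to rt
Reagents that add atoms: Eschenmoser's salt, C[N+](C)=C.[I-]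
Why: Mannich-type aminomethylation of the lactone enolate, which has no β-leaving group and coexists with the oxirane at −78 °C, should take place anti to the C6 branch on C7 (11S), a centre that is erased in the next step.

Step 16
Reactants: 23 Mannich base
Product: 25 (1R,6R,7R,8S,10R)-1,10-epoxy-6-O-TBS-germacra-4E,11(13)-dien-12,8-olide, via ammonium iodide 24 (not isolated)
Conditions: MeI, CH2Cl2–MeOH, rt; aq. NaHCO3, CH2Cl2, rt
Reagents that add atoms: none
Why: Exhaustive methylation followed by Hofmann-type E1cB loss of trimethylamine under bicarbonate installs the exocyclic C11=C13 bond under conditions too mild to touch the oxirane or the silyl ether.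

Step 17
Reactants: 25 methylene lactone TBS ether
Product: 26 (1R,6R,7S,8S,10R)-1,10-epoxy-6-hydroxygermacra-4E,11(13)-dien-12,8-olide
Conditions: Bu4NF, AcOH (1:1), THF, 0 °C to rt
Reagents that add atoms: none
Why: Fluoride-induced Si–O cleavage buffered with acetic acid keeps O6 protonated, so that acyl migration to a 12,6-lactone, conjugate addition to the methylene lactone and acid-induced transannular opening of the 1,10-oxirane are all avoided.

Step 18
Reactants: 26 allylic alcohol
Product: 27 (1R,4R,5R,6S,7S,8S,10R)-1,10:4,5-diepoxy-6-hydroxygermacr-11(13)-en-12,8-olide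
Conditions: mCPBA (1.2 equiv), CH2Cl2–aq. NaHCO3, 0 °C
Reagents that add atoms: 3-chloroperoxybenzoic acid, O=C(OO)c1cccc(Cl)c1
Why: Hydroxyl-directed (Henbest-type) peracid epoxidation, in which allylic 1,3-strain with the C15 methyl holds H6 in the olefin plane and so places O6 on the outer and C7 on the inner face of the E-cyclodecene unit, makes peripheral and OH-guided delivery coincide to give the threo (4R,5R)-oxirane, while the electron-poor C11=C13 bond does not react.

Step 19
Reactants: 27 diepoxy alcohol; 28 angelic acid, (Z)-2-methylbut-2-enoic acid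
Product: 30 target CNP0145353.1, via mixed anhydride 29 (not isolated)
Conditions: 28, 2,4,6-Cl3C6H2COCl, Et3N, toluene, rt; 27, 75 °C
Reagents that add atoms: none
Why: Yamaguchi-type mixed-anhydride esterification run without a nucleophilic catalyst is the known way to angelates of hindered secondary alcohols, because the alcohol attacks the less hindered angeloyl carbonyl and the absence of an acyl-transfer amine suppresses addition–elimination isomerisation of the Z double bond to the tiglate.

## Compound list

1 | (R)-4-benzyl-1,3-oxazolidin-2-one | O=C1N[C@H](Cc2ccccc2)CO1 | starting material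
2 | methyl 4-chloro-4-oxobutanoate | COC(=O)CCC(=O)Cl | starting material
3 | methyl 4-[(4R)-4-benzyl-2-oxo-1,3-oxazolidin-3-yl]-4-oxobutanoate | COC(=O)CCC(=O)N1[C@H](Cc2ccccc2)COC1=O | intermediate
4 | ethyl 2-(2-methyl-1,3-dioxolan-2-yl)acetate | CCOC(=O)CC1(C)OCCO1 | starting material
5 | 2-(2-methyl-1,3-dioxolan-2-yl)acetaldehyde | O=CCC1(C)OCCO1 | intermediate
6 | Z-dibutylboron enolate of imide 3 | COC(=O)C/C=C(\OB(CCCC)CCCC)N1[C@H](Cc2ccccc2)COC1=O | intermediate
7 | methyl (3R,4S)-3-[(4R)-4-benzyl-2-oxo-1,3-oxazolidine-3-carbonyl]-4-hydroxy-5-(2-methyl-1,3-dioxolan-2-yl)pentanoate (7R,8S syn-aldol) | COC(=O)C[C@H]([C@@H](O)CC1(C)OCCO1)C(=O)N1[C@H](Cc2ccccc2)COC1=O | intermediate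
8 | (4R)-4-benzyl-3-{(2S,3R)-2-[(2-methyl-1,3-dioxolan-2-yl)methyl]-5-oxooxolane-3-carbonyl}-1,3-oxazolidin-2-one (trans-lactone, 7R,8S) | CC1(OCCO1)C[C@@H]1OC(=O)C[C@H]1C(=O)N1[C@H](Cc2ccccc2)COC1=O | intermediate
9 | S-ethyl (2S,3R)-2-[(2-methyl-1,3-dioxolan-2-yl)methyl]-5-oxooxolane-3-carbothioate | CC1(OCCO1)C[C@@H]1OC(=O)C[C@H]1C(=O)SCC | intermediate
10 | (2S,3R)-2-[(2-methyl-1,3-dioxolan-2-yl)methyl]-5-oxooxolane-3-carbaldehyde | CC1(OCCO1)C[C@@H]1OC(=O)C[C@H]1C=O | intermediate
11 | pent-4-yn-1-ol | C#CCCCO | starting material
12 | (E)-alkenyl(dimethyl)alane of the dimethylaluminium alkoxide of 4-methylpent-4-en-1-ol | C[Al](C)/C=C(\C)CCCO[Al](C)C | intermediate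
13 | (E)-5-iodo-4-methylpent-4-en-1-ol | OCCC/C(C)=C/I | intermediate
14 | (E)-5-iodo-4-methylpent-4-enal | O=CCC/C(C)=C/I | intermediate
15 | (E)-1-iodo-5,5-dimethoxy-2-methylpent-1-ene | COC(OC)CC/C(C)=C/I | intermediate
16 | (6R,7S,8S)-trans-lactone bearing the (1R,2E)-1-hydroxy-6,6-dimethoxy-3-methylhex-2-enyl chain on C7 and the ketal side chain on C8 | CC1(OCCO1)C[C@@H]1OC(=O)C[C@H]1[C@H](O)/C=C(C)/CCC(OC)OC | intermediate
17 | (6R,7R,8S)-6-O-tert-butyldimethylsilyl ether of 16 | CC1(OCCO1)C[C@@H]1OC(=O)C[C@H]1[C@H](O[Si](C)(C)C(C)(C)C)/C=C(C)/CCC(OC)OC | intermediate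
18 | (6R,7R,8S)-trans-lactone keto-aldehyde, C10 methyl ketone, C1 aldehyde, 6-O-TBS, 4E-olefin, no C13 | CC(=O)C[C@@H]1OC(=O)C[C@H]1[C@H](O[Si](C)(C)C(C)(C)C)/C=C(C)/CCC=O | intermediate
19 | (1S,6R,7R,8S,10R)-1,10-dihydroxy-6-O-TBS-13-nor-germacr-4E-en-12,8-olide | C1C(=O)O[C@H]2C[C@@](C)(O)[C@@H](O)CC/C(C)=C/[C@@H](O[Si](C)(C)C(C)(C)C)[C@H]12 | intermediate
20 | (1S,6R,7R,8S,10R)-10-hydroxy-1-mesyloxy-6-O-TBS-13-nor-germacr-4E-en-12,8-olide | C1C(=O)O[C@H]2C[C@@](C)(O)[C@@H](OS(C)(=O)=O)CC/C(C)=C/[C@@H](O[Si](C)(C)C(C)(C)C)[C@H]12 | intermediate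
21 | (1R,6R,7R,8S,10R)-1,10-epoxy-6-O-TBS-13-nor-germacr-4E-en-12,8-olide | C1C(=O)O[C@H]2C[C@@]3(C)O[C@@H]3CC/C(C)=C/[C@@H](O[Si](C)(C)C(C)(C)C)[C@H]12 | intermediate
22 | lithium enolate (C11=C12–OLi) of 21 | C1=C(O[Li])O[C@H]2C[C@@]3(C)O[C@@H]3CC/C(C)=C/[C@@H](O[Si](C)(C)C(C)(C)C)[C@H]12 | intermediate
23 | (11S)-11-(dimethylaminomethyl) derivative of 21 | CN(C)C[C@H]1C(=O)O[C@H]2C[C@@]3(C)O[C@@H]3CC/C(C)=C/[C@@H](O[Si](C)(C)C(C)(C)C)[C@H]12 | intermediate
24 | trimethylammonium iodide of 23 | C[N+](C)(C)C[C@H]1C(=O)O[C@H]2C[C@@]3(C)O[C@@H]3CC/C(C)=C/[C@@H](O[Si](C)(C)C(C)(C)C)[C@H]12.[I-] | intermediate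
25 | (1R,6R,7R,8S,10R)-1,10-epoxy-6-O-TBS-germacra-4E,11(13)-dien-12,8-olide | C=C1C(=O)O[C@H]2C[C@@]3(C)O[C@@H]3CC/C(C)=C/[C@@H](O[Si](C)(C)C(C)(C)C)[C@H]12 | intermediate
26 | (1R,6R,7S,8S,10R)-1,10-epoxy-6-hydroxygermacra-4E,11(13)-dien-12,8-olide | C=C1C(=O)O[C@H]2C[C@@]3(C)O[C@@H]3CC/C(C)=C/[C@@H](O)[C@H]12 | intermediate
27 | (1R,4R,5R,6S,7S,8S,10R)-1,10:4,5-diepoxy-6-hydroxygermacr-11(13)-en-12,8-olide | C=C1C(=O)O[C@H]2C[C@@]3(C)O[C@@H]3CC[C@@]3(C)O[C@@H]3[C@@H](O)[C@H]12 | intermediate
28 | angelic acid, (Z)-2-methylbut-2-enoic acid | C/C=C(/C)C(=O)O | starting material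
29 | angelic 2,4,6-trichlorobenzoic anhydride | C/C=C(/C)C(=O)OC(=O)c1c(Cl)cc(Cl)cc1Cl | intermediate
30 | CNP0145353.1, (1R,4R,5R,6S,7R,8S,10R)-6-angeloyloxy-1,10:4,5-diepoxygermacr-11(13)-en-12,8-olide | C=C1C(=O)O[C@H]2C[C@@]3(C)O[C@@H]3CC[C@@]3(C)O[C@@H]3[C@@H](OC(=O)/C(C)=C\C)[C@H]12 | target

## Step count

- Total step count: 19.
- Longest linear sequence: 15 steps (steps 1, 3–5 and 9–19). The branch from 4 through step 2 is equally long, and the branch from 11 has 14 steps.

## Steps most likely to fail

**Step 12.**
- Risk: ring closure may be too slow, so that plain reduction of the aldehyde and intermolecular coupling take over. Control at C1 may also be lost if the bond forms through a transoid C9–C10–C1–C2 torsion, which leads to the trans-diol. This diastereomer question is the open point of the route.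
- Fallback, from 18 back to 21: the C1–C10 carbonyl coupling is kept, but the oxirane is no longer made by displacement.
  - The coupling of 18 (SmI2 as above) then furnishes the trans-diol (1R,6R,7R,8S,10R)-1,10-dihydroxy-6-O-TBS-13-nor-germacr-4E-en-12,8-olide F1.
  - Thiocarbonyldiimidazole and 4-(dimethylamino)pyridine in toluene at 80 °C convert it into the cyclic 1,10-thionocarbonate F2.
  - Corey–Winter elimination with 1,3-dimethyl-2-phenyl-1,3,2-diazaphospholidine at 40 °C is a stereospecific syn elimination and gives the 1(10)E,4E-diene F3.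
  - One equivalent of buffered mCPBA at −20 °C should epoxidise the more electron-rich 1(10)-olefin, because the 4,5-olefin is deactivated and shielded by the allylic silyl ether. Attack from the periphery of the crown conformer, which has both ring methyls on the β face, gives 21.

**Step 9.**
- Risk: the steric difference between the C8 and C11 branches of the lactone is modest, so Felkin–Anh facial selectivity may be poor. Migration of the lactone acyl group to the new C6 alkoxide may also set in during a slow coupling.
- Fallback, from 16 (taken as its C6 epimer mixture) back to 16: the C6 centre is set by reagent-controlled C–H rather than C–C bond formation.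
  - Dess–Martin oxidation of the mixture gives the (7R,8S)-E-enone F4.
  - CBS reduction follows with (R)-1-methyl-3,3-diphenyltetrahydro-1H,3H-pyrrolo[1,2-c][1,3,2]oxazaborole and catecholborane in toluene at −78 °C. The alkenyl arm takes the place of the large group, so the reduction should deliver the 6R alcohol 16 against the modest substrate bias.
  - The product is silylated at once as in step 10.

**Step 19.**
- Risk: O6 is flanked by the 4,5-oxirane and the ring-fusion carbon C7, so acylation may be slow. Z-to-E isomerisation of the acyl donor at 75 °C and migration of the lactone to O6 could then compete.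
- Fallback, from 26 back to 30: the order of the last two operations is reversed and the epoxidation is put under reagent control.
  - The less hindered allylic alcohol 26 is esterified with mixed anhydride 29 at lower temperature to give the 6-O-angeloyl-1,10-epoxygermacra-4E,11(13)-dien-12,8-olide F5.
  - Shi epoxidation follows with the D-fructose-derived ketone (1,2:4,5-di-O-isopropylidene-β-D-erythro-2,3-hexodiulo-2,6-pyranose), Oxone (2KHSO5·KHSO4·K2SO4) and K2CO3 in MeCN–dimethoxymethane–aqueous buffer at 0 °C. This catalyst gives R,R-epoxides from E-trisubstituted olefins and is matched with peripheral attack, so it should oxidise only C4=C5 and give 30. The two conjugated olefins are too electron-poor to react.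

Further compounds
F1 | step 12 | (1R,6R,7R,8S,10R)-1,10-dihydroxy-6-O-TBS-13-nor-germacr-4E-en-12,8-olide (trans-diol) | C1C(=O)O[C@H]2C[C@@](C)(O)[C@H](O)CC/C(C)=C/[C@@H](O[Si](C)(C)C(C)(C)C)[C@H]12
F2 | step 12 | cyclic 1,10-thionocarbonate of F1 | C1C(=O)O[C@H]2C[C@@]3(C)OC(=S)O[C@@H]3CC/C(C)=C/[C@@H](O[Si](C)(C)C(C)(C)C)[C@H]12
F3 | step 12 | (6R,7R,8S)-6-O-TBS-13-nor-germacra-1(10)E,4E-dien-12,8-olide | C1C(=O)O[C@H]2C/C(C)=C/CC/C(C)=C/[C@@H](O[Si](C)(C)C(C)(C)C)[C@H]12
F4 | step 9 | (7R,8S)-trans-lactone E-enone (C6 ketone of 16) | CC1(OCCO1)C[C@@H]1OC(=O)C[C@H]1C(=O)/C=C(C)/CCC(OC)OC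
F5 | step 19 | (1R,6R,7R,8S,10R)-6-angeloyloxy-1,10-epoxygermacra-4E,11(13)-dien-12,8-olide | C=C1C(=O)O[C@H]2C[C@@]3(C)O[C@@H]3CC/C(C)=C/[C@@H](OC(=O)/C(C)=C\C)[C@H]12
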